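A one-step world has J.D growing just as fast as the gas crosses into solution, and the reckoning ends there. The flask has more ways than that, and D starts at nothing.

    J → Q (k1 = 0.0037 s⁻¹)
    D → Z (k2 = 0.064 s⁻¹)
    G ⇌ D, rate k3*(csat - [D]) (k3 = 0.24 s⁻¹, csat = 0.0070 mM)
    J + D ⇌ J.D (K4 = 1.2 × 10⁶ M⁻¹, k4 = 7000 M⁻¹ s⁻¹)

J 2.0 × 10⁻⁴ M; G 0.0070 mM (held); time 3.0 min

- amount of J.D at 3.0 min, in percent of the J charged
- the change that raises the amount of J.D at 3.0 min, in percent of the J charged most ("none" if none brings more than 2 percentage points) (dawn / winter / none)
- amount of J.D at 3.0 min, in percent of the J charged, after dawn

The bench rule lets J catch every dissolved D, so J.D grows at the transfer coefficient times the saturation concentration, and that delivery matches the charge of J in 1.98 min, shorter than the run. Because D's half-life by the forward rate of its step with J, with J as charged, 0.50 s, is far shorter than the run, D can be treated as balanced among its ways. With the way back from J.D set aside, its capture share is then J's catching rate (rate constant times J) over that same rate plus the transfer coefficient plus D's decay constant. The rule stops working at J = 4.34 × 10⁻⁵ M, which is 21.7% of the charge, for there this share falls to half.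

Replacing the falling J by a mean of half the charge gives a capture share of 69.7%. Captured delivery over the rate of J into Q at that mean gives 3.17: the mean split, J.D made per Q made, a selectivity factor. With the charge counted as fully reacted, my figure for y is 76.0%. Dawn doubles the split to 6.33 and gives 86.4%. Winter also lowers the capture share, so its split is smaller, 5.11, and I choose dawn.

The forecast, holding that “D relaxes in about a second”, gives 63% for y and 78.5% after dawn, both lower than mine, and it also chooses dawn.

The simulation gives 63.5%, dawn with a gain of 15 percentage points against 7.5 points for winter, and 78.0% after dawn. At 1.50 min the flask held J at 30.6%, J.D at 49.0% and Q at 20.4%. By 3.00 min J in the flask stood at 10.4%, below the border, and J.D per Q read 2.43, less than the mean split. For the flask charged with 8.0 × 10⁻⁴ M of J, the mean split is 1.02, which becomes 0.785 when scaled by this flask's reading over its mean split, and that flask read 0.812.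

The constants used here are those of an exercise; no experiment stands behind them.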